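The initiator is our yardstick. We divide the product by the initiator charged and call that the turnover count.

common to all: temperature 70 °C

|  | substrate | coupling partner | initiator | remark | time |
|---|---|---|---|---|---|
| ochre | 50 mM | 31.4 mM | 0.17 mM | run made earlier |  |
| blue | 66 mM | 31.4 mM | 0.17 mM | run made earlier |  |
| Thursday's | 33 mM | 20.0 mM | 0.25 mM |  | 10 d |
| Friday's | 33 mM | 31.4 mM | 0.17 mM |  | 10 d |

| run | time / d | product / % | substrate / % |
|---|---|---|---|
| ochre | 0.625 | 13 | 83 |
| ochre | 1.25 | 25 | 75 |
| ochre | 1.67 | 27 | 70 |
| ochre | 2.50 | 35 | 63 |
| ochre | 3.00 | 36 | 60 |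
| ochre | 4.00 | 42 | 61 |
| blue | 0.625 | 12 | 89 |
| blue | 1.25 | 17 | 80 |
| blue | 1.67 | 19 | 75 |
| blue | 2.50 | 28 | 69 |
| blue | 3.00 | 29 | 71 |
| blue | 4.00 | 32 | 67 |

(standard deviation of a reading: 2 percentage points)

1. which one finishes higher in amount of product, in percent of the substrate charged ("neither" within 2 percentage points) (Thursday's / Friday's / neither)
2. amount of product at the end, in percent of the substrate charged, Thursday's
3. amount of product at the end, in percent of the substrate charged, Friday's

- no earlier run changes the charge of initiator; that part of a forecast is a guess

In the ochre run the initiator is 0.340 % of the substrate charge, and in the blue run 0.258 %. Product at the last reading, 42 % and 32 %, gives counts of 124 and 124. So between these two charges the count does not follow the substrate.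

But the count is still rising, and this is our weak link. Averaged over both runs, it gains 69.8 up to 1.25 d, then 36.1 up to 2.50 d, then 18.1 up to 4.00 d. The second gain is half the first, and the third half the second. Such halving, carried on, adds the last gain once more and reaches 142. But the last span is the longer, 1.50 d against 1.25 d, so we read the fall as steeper and take that figure as a top. We settle midway, at 133, as the final turnover count, the product made per initiator charged.

Friday's has the ochre run's initiator and coupling partner, so we keep the count. Its initiator is 0.515 % of its substrate, which gives 68.5 % product.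

Thursday's needs a guess. In the ochre run the final count uses 72.0 % of the coupling partner. We take that use as first order in coupling partner and let it grow with the square root of the initiator, a factor of 1.21. The fraction left, 28.0 %, raised to that power becomes 21.4 %. So Thursday's gives 47.6 % product, and we name Friday's.

The forecast, holding that “Friday's repeats this chemistry”, named Friday's, with 53 % for Thursday's and 70 % for Friday's, both above ours.

The flasks give 48.6 % for Thursday's and 64.8 % for Friday's, so Friday's finishes higher.

    initiator → 2 initiating radical (k = 6.50 × 10⁻⁶ s⁻¹, Ea = 110 kJ mol⁻¹)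
    substrate + initiating radical → capped initiator + first chain carrier (k = 37000 M⁻¹ s⁻¹, Ea = 37.0 kJ mol⁻¹)
    coupling partner + first chain carrier → product + second chain carrier (k = 6400 M⁻¹ s⁻¹, Ea = 19.0 kJ mol⁻¹)
    substrate + second chain carrier → released group + first chain carrier (k = 1500 M⁻¹ s⁻¹, Ea = 36.0 kJ mol⁻¹)
    first chain carrier → ended carrier (k = 1.00 s⁻¹, Ea = 84.0 kJ mol⁻¹)
    2 second chain carrier → ended chains A (k = 2.00 × 10⁷ M⁻¹ s⁻¹, Ea = 23.0 kJ mol⁻¹)
    2 first chain carrier → ended chains B (k = 7.00 × 10⁸ M⁻¹ s⁻¹, Ea = 13.0 kJ mol⁻¹)
    (constants at 70 °C)

Friday's count comes to 126, below our 133. After 10.0 d in Friday's, 32 % of the coupling partner and 34 % of the substrate remain, while the initiator is down to 0.36 %. The half-life of coupling partner in Friday's by the step that makes product is then 160 d, far longer than the 10 d allowed. A neighbour flask, Friday's recipe with 130 mM of substrate, gets 17.4 % from our count, and it ends at 17.3 %.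

(All runs were computed with constants of no real substance, noise included.)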